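**Retrosynthetic overview**
- The C40 chain is cut at C10=C11 and C10'=C11' (two Horner–Wadsworth–Emmons olefinations), giving a C12 tetraene bis-phosphonate (C11–C11') and two C14 "retro" aldehydes, one per ring.
- The C12 bis-phosphonate comes from joining two molecules of a C6 enynyl phosphonate at C15–C15' (hydrozirconation, then copper-mediated homocoupling).
- Each C14 aldehyde comes from a Heck reaction of methacrolein with the exocyclic enol triflate of a C10 ring aldehyde; the enolate C=C becomes the retro double bond C6=C7 (C6'=C7').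
- Each ring aldehyde comes from an acyclic enol acetate by proton-initiated closure of the C1–C6 bond (the bond the carotenoid cyclases make), terminated by the enol ester; C5' is carried in from (S)-citronellal.
- Ring order: the saturated ring B (C1'–C6') is closed in step 1 and the cyclohexene ring A (C1–C6) in step 4, both before any polyene exists.

Assumption: carotenoid numbering locates atoms (unprimed = half with ring A, primed = half with ring B); the target is (5'S,6E,6'E)-all-E, and the (S)-citronellal used is of high ee because its ee becomes that of the product.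

**Step 1**
Reactants: 1 (S)-citronellal, (3S)-3,7-dimethyloct-6-enal
Product: 3 (1R,6S)-2,2,6-trimethylcyclohexane-1-carbaldehyde, via citronellal enol acetate 2 (not isolated)
Conditions: Ac2O, Et3N, KOAc (cat.), 120 °C; evaporate; 85% H3PO4, toluene, 50 °C; H2O work-up
Reagents that add atoms: none
Why: Enol-ester-terminated cation–olefin cyclization: Markovnikov protonation of the trisubstituted alkene gives the tertiary cation, the enol acetate carbon closes the six-membered ring through a chair, and the acyloxycarbenium ion is hydrolysed to the aldehyde; C6 is C3 of (S)-citronellal and is never touched, and the new C1 centre (mainly trans) is erased in step 2.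

**Step 2**
Reactants: 3 (1R,6S)-2,2,6-trimethylcyclohexane-1-carbaldehyde
Product: 5 (E)-[(6S)-2,2,6-trimethylcyclohexylidene]methyl trifluoromethanesulfonate, via potassium enolate 4 (not isolated)
Conditions: KN(SiMe3)2, THF, −78 °C; PhNTf2, −78 → 0 °C; minor Z isomer removed on AgNO3-doped SiO2
Reagents that add atoms: N-phenylbis(trifluoromethanesulfonimide), O=S(=O)(N(c1ccccc1)S(=O)(=O)C(F)(F)F)C(F)(F)F
Why: Enol triflate formation by deprotonation of the single α-hydrogen and O-sulfonylation; the enolate oxygen is expected to sit beside the CHMe carbon and not the quaternary CMe2 carbon (allylic strain), which is the E geometry that later places C8' syn to C5', and C6(S) is not involved.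

**Step 3**
Reactants: 5 (E)-[(6S)-2,2,6-trimethylcyclohexylidene]methyl trifluoromethanesulfonate; 6 methacrolein (2-methylprop-2-enal)
Product: 7 (2E)-2-methyl-4-[(1E,6S)-2,2,6-trimethylcyclohexylidene]but-2-enal
Conditions: Pd(OAc)2 (5 mol %), PPh3 (10 mol %), n-Bu4NCl, NaHCO3, DMF, 60 °C
Reagents that add atoms: none
Why: Mizoroki–Heck reaction of an enol triflate: oxidative addition to zerovalent palladium retains the exocyclic geometry, insertion occurs at the CH2 end of methacrolein, and syn β-hydride elimination gives the (2E)-dienal (C8'=C9'); the weak base does not touch the ε-C–H at the stereocentre.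

**Step 4**
Reactants: 8 citral (3,7-dimethylocta-2,6-dienal, commercial E/Z mixture)
Product: 10 (±)-2,6,6-trimethylcyclohex-2-ene-1-carbaldehyde, via citral dienol acetate 9 (not isolated)
Conditions: Ac2O, Et3N, KOAc (cat.), 120 °C; evaporate; 85% H3PO4, toluene, 50 °C; H2O work-up; distil
Reagents that add atoms: none
Why: The same enol-ester-terminated proton-initiated cyclization: C2 of the dienol acetate attacks the tertiary cation so that the C3=C4 double bond ends up in the ring (α-cyclocitral), the dienol acetate isomers equilibrate under the acid, and the racemic new centre is erased in step 5.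

**Step 5**
Reactants: 10 (±)-2,6,6-trimethylcyclohex-2-ene-1-carbaldehyde
Product: 12 (E)-(2,6,6-trimethylcyclohex-2-en-1-ylidene)methyl trifluoromethanesulfonate, via potassium dienolate 11 (not isolated)
Conditions: KN(SiMe3)2, THF, −78 °C; PhNTf2, −78 → 0 °C
Reagents that add atoms: N-phenylbis(trifluoromethanesulfonimide), O=S(=O)(N(c1ccccc1)S(=O)(=O)C(F)(F)F)C(F)(F)F
Why: Enol triflate formation from the doubly activated α-hydrogen; the dienolate oxygen avoids the in-plane ring methyl on C5 and sits beside CMe2, which is the E geometry of the natural retro ring (C8 syn to C1).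

**Step 6**
Reactants: 12 (E)-(2,6,6-trimethylcyclohex-2-en-1-ylidene)methyl trifluoromethanesulfonate; 6 methacrolein
Product: 13 (2E)-2-methyl-4-[(1E)-2,6,6-trimethylcyclohex-2-en-1-ylidene]but-2-enal
Conditions: Pd(OAc)2 (5 mol %), PPh3 (10 mol %), n-Bu4NCl, NaHCO3, DMF, 60 °C
Reagents that add atoms: none
Why: Mizoroki–Heck reaction as in step 3, with retention at C6=C7 and E-selective β-hydride elimination at C8=C9; any 6Z isomer can be equilibrated to the more stable 6E form at this achiral stage.

**Step 7**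
Reactants: 14 (2E)-3-methylpent-2-en-4-yn-1-ol
Product: 16 diethyl [(2E)-3-methylpent-2-en-4-yn-1-yl]phosphonate, via allylic bromide 15 (not isolated)
Conditions: PBr3, pyridine (cat.), Et2O, −10 °C; then P(OEt)3, 100 °C
Reagents that add atoms: triethyl phosphite, CCOP(OCC)OCC
Why: Bromination of the primary allylic alcohol (SN2, no allylic shift) followed by the Michaelis–Arbuzov reaction; the E-trisubstituted double bond (later C12=C13) is untouched.

**Step 8**
Reactants: 16 diethyl [(2E)-3-methylpent-2-en-4-yn-1-yl]phosphonate (two molecules, joined at their alkyne termini)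
Product: 19 tetraethyl [(2E,4E,6E,8E)-3,8-dimethyldeca-2,4,6,8-tetraene-1,10-diyl]bis(phosphonate), via dienylzirconocene 17 (not isolated), via dienylcopper 18 (not isolated)
Conditions: Cp2Zr(H)Cl (1.1 equiv per alkyne), THF, 25 °C; then CuCl (1.1 equiv per alkyne), 0 → 50 °C
Reagents that add atoms: diethyl [(2E)-3-methylpent-2-en-4-yn-1-yl]phosphonate (the second molecule of 16), C#C/C(C)=C/CP(=O)(OCC)OCC
Why: Schwartz hydrozirconation adds Zr–H syn to the terminal alkyne of each molecule of 16 with zirconium at the terminal carbon, and transmetalation to copper followed by copper-mediated homocoupling of the two alkenyl groups with retention forms the C15–C15' bond as an (E,E)-diene, so the symmetrical C12 unit is built from two identical C6 halves.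

**Step 9**
Reactants: 19 tetraethyl [(2E,4E,6E,8E)-3,8-dimethyldeca-2,4,6,8-tetraene-1,10-diyl]bis(phosphonate); 13 (2E)-2-methyl-4-[(1E)-2,6,6-trimethylcyclohex-2-en-1-ylidene]but-2-enal; 7 (2E)-2-methyl-4-[(1E,6S)-2,2,6-trimethylcyclohexylidene]but-2-enal
Product: 23 (5'S,6E,6'E)-4,5'-retro-β,β-carotene, via bis-phosphonate monoanion 20 (not isolated), via C26 phosphonate 21 (not isolated), via C26 phosphonate anion 22 (not isolated)
Conditions: NaN(SiMe3)2 (1.0 equiv), THF, −78 °C; 13, −78 → 0 °C; NaN(SiMe3)2 (1.0 equiv), −78 °C; 7, −78 → 25 °C; N2, dark; crystallise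
Reagents that add atoms: none
Why: Two consecutive Horner–Wadsworth–Emmons olefinations: one equivalent of base gives only the monoanion (a second charge in the same π system is much harder), which adds to 13 at −78 °C before proton exchange and eliminates on warming to the E-alkene C10=C11; the second equivalent then olefinates 7 at C10'=C11', carbonyl addition being faster than deprotonation at C5'.

**Compound list**
1 | (S)-citronellal, (3S)-3,7-dimethyloct-6-enal | O=CC[C@@H](C)CCC=C(C)C | starting material
2 | (3S)-3,7-dimethylocta-1,6-dien-1-yl acetate (E/Z mixture, E drawn) | CC(=O)O/C=C/[C@@H](C)CCC=C(C)C | intermediate (not isolated)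
3 | (1R,6S)-2,2,6-trimethylcyclohexane-1-carbaldehyde (trans; the C1 epimer is equally usable) | O=C[C@@H]1[C@@H](C)CCCC1(C)C | intermediate
4 | potassium (E)-[(6S)-2,2,6-trimethylcyclohexylidene]methanolate | [K+].[O-]/C=C1\[C@@H](C)CCCC1(C)C | intermediate (not isolated)
5 | (E)-[(6S)-2,2,6-trimethylcyclohexylidene]methyl trifluoromethanesulfonate | FC(F)(F)S(=O)(=O)O/C=C1\[C@@H](C)CCCC1(C)C | intermediate
6 | methacrolein, 2-methylprop-2-enal | C=C(C)C=O | starting material
7 | (2E)-2-methyl-4-[(1E,6S)-2,2,6-trimethylcyclohexylidene]but-2-enal | O=C/C(C)=C/C=C1\[C@@H](C)CCCC1(C)C | intermediate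
8 | citral, 3,7-dimethylocta-2,6-dienal (E/Z mixture, E drawn) | CC(C)=CCC/C(C)=C/C=O | starting material
9 | 3,7-dimethylocta-1,3,6-trien-1-yl acetate (mixture of double-bond isomers) | CC(=O)OC=CC(C)=CCC=C(C)C | intermediate (not isolated)
10 | (±)-2,6,6-trimethylcyclohex-2-ene-1-carbaldehyde (α-cyclocitral) | O=CC1C(C)=CCCC1(C)C | intermediate
11 | potassium (E)-(2,6,6-trimethylcyclohex-2-en-1-ylidene)methanolate | CC1=CCCC(C)(C)\C1=C/[O-].[K+] | intermediate (not isolated)
12 | (E)-(2,6,6-trimethylcyclohex-2-en-1-ylidene)methyl trifluoromethanesulfonate | CC1=CCCC(C)(C)\C1=C/OS(=O)(=O)C(F)(F)F | intermediate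
13 | (2E)-2-methyl-4-[(1E)-2,6,6-trimethylcyclohex-2-en-1-ylidene]but-2-enal | CC1=CCCC(C)(C)\C1=C/C=C(C)/C=O | intermediate
14 | (2E)-3-methylpent-2-en-4-yn-1-ol | C#C/C(C)=C/CO | starting material
15 | (3E)-5-bromo-3-methylpent-3-en-1-yne | C#C/C(C)=C/CBr | intermediate (not isolated)
16 | diethyl [(2E)-3-methylpent-2-en-4-yn-1-yl]phosphonate | C#C/C(C)=C/CP(=O)(OCC)OCC | intermediate
17 | chlorobis(cyclopentadienyl)[(1E,3E)-5-(diethoxyphosphoryl)-3-methylpenta-1,3-dien-1-yl]zirconium (Cp drawn σ-bonded) | CCOP(=O)(OCC)C/C=C(C)/C=C/[Zr](Cl)(C1C=CC=C1)C1C=CC=C1 | intermediate (not isolated)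
18 | [(1E,3E)-5-(diethoxyphosphoryl)-3-methylpenta-1,3-dien-1-yl]copper | CCOP(=O)(OCC)C/C=C(C)/C=C/[Cu] | intermediate (not isolated)
19 | tetraethyl [(2E,4E,6E,8E)-3,8-dimethyldeca-2,4,6,8-tetraene-1,10-diyl]bis(phosphonate) | CCOP(=O)(OCC)C/C=C(C)/C=C/C=C/C(C)=C/CP(=O)(OCC)OCC | intermediate
20 | sodium salt of 19 deprotonated at one P–CH2 | [Na+].CCOP(=O)(OCC)[CH-]/C=C(C)/C=C/C=C/C(C)=C/CP(=O)(OCC)OCC | intermediate (not isolated)
21 | diethyl {(2E,4E,6E,8E,10E,12E)-3,8,12-trimethyl-14-[(1E)-2,6,6-trimethylcyclohex-2-en-1-ylidene]tetradeca-2,4,6,8,10,12-hexaen-1-yl}phosphonate | CC1=CCCC(C)(C)\C1=C/C=C(C)/C=C/C=C(C)/C=C/C=C/C(C)=C/CP(=O)(OCC)OCC | intermediate (not isolated)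
22 | sodium salt of 21 deprotonated at P–CH2 | [Na+].CC1=CCCC(C)(C)\C1=C/C=C(C)/C=C/C=C(C)/C=C/C=C/C(C)=C/[CH-]P(=O)(OCC)OCC | intermediate (not isolated)
23 | (5'S,6E,6'E)-4,5'-retro-β,β-carotene; (6E)-1,5,5-trimethyl-6-{(2E,4E,6E,8E,10E,12E,14E,16E)-3,7,12,16-tetramethyl-18-[(1E,6S)-2,2,6-trimethylcyclohexylidene]octadeca-2,4,6,8,10,12,14,16-octaen-1-ylidene}cyclohex-1-ene | CC1=CCCC(C)(C)\C1=C/C=C(C)/C=C/C=C(C)/C=C/C=C/C(C)=C/C=C/C(C)=C/C=C1\[C@@H](C)CCCC1(C)C | target

**Totals**
Total steps: 9. Longest linear sequence: 4 steps (1 → 2 → 3 → 9, or 4 → 5 → 6 → 9).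

**Steps most likely to fail**

First, step 1. The enol acetate can be hydrolysed before the ring closes, and free citronellal then gives isopulegol by the carbonyl-ene path. The fallback sets out from 2, now distilled, and replaces the proton by a carbon-philic electrophile that opens the same Markovnikov cation but cannot hydrolyse the enol ester. Hg(OTf)2 in MeNO2 at −20 °C, then aqueous NaCl, gives the organomercurial (1R,6S)-3-(chloromercurio)-2,2,6-trimethylcyclohexane-1-carbaldehyde F1. Bu3SnH (toluene, 25 °C) then exchanges C–Hg for C–H, and the route is rejoined at 3.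

Second, step 2. The two faces of the enolate are flanked by CHMe and CMe2, so the E/Z ratio may be modest and the isomers hard to separate. The fallback sets out from 3 and gives up control at this point. Tf2O with 2,6-di-tert-butyl-4-methylpyridine in CH2Cl2 gives 5 mixed with (Z)-[(6S)-2,2,6-trimethylcyclohexylidene]methyl trifluoromethanesulfonate F2, and the Heck reaction of step 3 is run on the mixture. Dienal 7 is separated on AgNO3-doped silica from (2E)-2-methyl-4-[(1Z,6S)-2,2,6-trimethylcyclohexylidene]but-2-enal F3. F3 is returned to the 7/F3 equilibrium with PhSSPh under visible light (reversible thiyl-radical addition) and recycled, so the material converges on 7, where the route is rejoined.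

Third, step 9. The one-pot double olefination can scramble (symmetrical C40 by-products), give Z isomers, or erode C5' by ε-deprotonation of 7. The fallback sets out from 16 (with 13 and 7) and moves the final union to an sp2–sp2 coupling at C15–C15'. Separate Horner–Wadsworth–Emmons reactions of 16 (NaN(SiMe3)2, THF, −78 → 0 °C) with 13 and with 7 give the enynes (6E)-6-[(2E,4E,6E)-3,7-dimethylnona-2,4,6-trien-8-yn-1-ylidene]-1,5,5-trimethylcyclohex-1-ene F4 and (2E,3S)-2-[(2E,4E,6E)-3,7-dimethylnona-2,4,6-trien-8-yn-1-ylidene]-1,1,3-trimethylcyclohexane F5. Cp2Zr(H)Cl then I2 converts F4 into (6E)-6-[(2E,4E,6E,8E)-9-iodo-3,7-dimethylnona-2,4,6,8-tetraen-1-ylidene]-1,5,5-trimethylcyclohex-1-ene F6. Cp2Zr(H)Cl converts F5 into chlorobis(cyclopentadienyl){(1E,3E,5E,7E)-3,7-dimethyl-9-[(1E,6S)-2,2,6-trimethylcyclohexylidene]nona-1,3,5,7-tetraen-1-yl}zirconium F7. Negishi coupling of F7 with F6 (ZnCl2, Pd(PPh3)4, THF) comes back to the route at 23.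

**Further compounds**
F1 | step 1 | (1R,6S)-3-(chloromercurio)-2,2,6-trimethylcyclohexane-1-carbaldehyde (configuration at C3 not fixed) | O=C[C@@H]1[C@@H](C)CCC([Hg]Cl)C1(C)C
F2 | step 2 | (Z)-[(6S)-2,2,6-trimethylcyclohexylidene]methyl trifluoromethanesulfonate | FC(F)(F)S(=O)(=O)O/C=C1/[C@@H](C)CCCC1(C)C
F3 | step 2 | (2E)-2-methyl-4-[(1Z,6S)-2,2,6-trimethylcyclohexylidene]but-2-enal | O=C/C(C)=C/C=C1/[C@@H](C)CCCC1(C)C
F4 | step 9 | (6E)-6-[(2E,4E,6E)-3,7-dimethylnona-2,4,6-trien-8-yn-1-ylidene]-1,5,5-trimethylcyclohex-1-ene | CC1=CCCC(C)(C)\C1=C/C=C(C)/C=C/C=C(C)/C#C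
F5 | step 9 | (2E,3S)-2-[(2E,4E,6E)-3,7-dimethylnona-2,4,6-trien-8-yn-1-ylidene]-1,1,3-trimethylcyclohexane | C#C/C(C)=C/C=C/C(C)=C/C=C1\[C@@H](C)CCCC1(C)C
F6 | step 9 | (6E)-6-[(2E,4E,6E,8E)-9-iodo-3,7-dimethylnona-2,4,6,8-tetraen-1-ylidene]-1,5,5-trimethylcyclohex-1-ene | CC1=CCCC(C)(C)\C1=C/C=C(C)/C=C/C=C(C)/C=C/I
F7 | step 9 | chlorobis(cyclopentadienyl){(1E,3E,5E,7E)-3,7-dimethyl-9-[(1E,6S)-2,2,6-trimethylcyclohexylidene]nona-1,3,5,7-tetraen-1-yl}zirconium (Cp drawn σ-bonded) | Cl[Zr](/C=C/C(C)=C/C=C/C(C)=C/C=C1\[C@@H](C)CCCC1(C)C)(C2C=CC=C2)C2C=CC=C2
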